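The route rests on cutting C5–C6, the bond between a bridgehead and the gem-dimethyl carbon. With that bond cut and the C5 prenyl and C3 aroyl groups removed, ring B (C1-C2-C3-C4-C5-C9) has a mirror plane through C1 and C4. This plane exchanges C2=C3 with C9=C5, so C1 is only prochiral. The precursor is a Birch-derived 1-geranyl-2,6-dimethoxycyclohexa-2,5-diene. Its second arm on C1 (C8-C7-C6) holds the only stereocentre, C7, and a tertiary leaving group on C6, kept as an acetate and turned into the chloride only in the flask. Ionisation lets one diastereotopic enol ether attack through C5. In one operation ring A closes, C7 dictates C1 and C5, and the C9 ketone is unmasked.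

Key step: step 11

Numbering (bicyclo[3.3.1]nonane, also used for the open-chain precursors):
- C1 is the bridgehead with geranyl.
- C2, C3 and C4 form the three-carbon bridge, with oxygen on C2 and C4 and the aroyl group on C3.
- C5 is the bridgehead with prenyl, C6 is CMe2, C7 is CH(prenyl), C8 is CH2, and C9 is the one-carbon keto bridge.
- Ring A is C1-C8-C7-C6-C5-C9 and ring B is C1-C2-C3-C4-C5-C9.
- C2'=C3' is the geranyl double bond nearest C1.
- The C7 prenyl of the target is exo (equatorial on chair ring A). C7 keeps one spatial arrangement from step 2 on, and its descriptor changes only when priorities change.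

Assumption: the enolised triketone is drawn as the C2-enol/C4-keto tautomer of the target SMILES (the tautomers equilibrate freely and need no control), and 5-methylhex-4-enoic acid is taken as a catalogue compound.

Step 1
Reactants: 1 5-methylhex-4-enoic acid; 2 (S)-4-benzyl-1,3-oxazolidin-2-one
Product: 4 (S)-4-benzyl-3-(5-methylhex-4-enoyl)-1,3-oxazolidin-2-one, via mixed pivalic anhydride 3 (not isolated)
Conditions: t-BuCOCl, Et3N, THF, −20 °C; then LiCl, 2, −20 °C → rt
Reagents that add atoms: none
Why: Mixed-anhydride N-acylation of an oxazolidinone (LiCl/Et3N variant) needs no strong base, the hindered pivaloyl carbonyl steers attack to the hexenoyl carbonyl, the alkene is inert, and no stereocentre is formed.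

Step 2
Reactants: 4 (S)-4-benzyl-3-(5-methylhex-4-enoyl)-1,3-oxazolidin-2-one; 5 acetone
Product: 7 (S)-4-benzyl-3-[(2R)-2-(2-hydroxypropan-2-yl)-5-methylhex-4-enoyl]-1,3-oxazolidin-2-one, via lithium (Z)-enolate 6 (not isolated)
Conditions: LiN(i-Pr)2, THF, −78 °C; 5 (dry, excess), −78 °C; AcOH in THF at −78 °C
Reagents that add atoms: none
Why: In this auxiliary-controlled lithium-enolate aldol addition to a ketone, the lithium-chelated (Z)-enolate exposes the face opposite the benzyl group (the same sense as in imide alkylation), so acetone adds there and sets C7, acetone creates no second stereocentre, and the cold acidic quench forestalls retro-aldol cleavage.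

Step 3
Reactants: 7 aldol adduct
Product: 8 (S)-4-benzyl-3-[(2R)-5-methyl-2-(2-triethylsilyloxypropan-2-yl)hex-4-enoyl]-1,3-oxazolidin-2-one
Conditions: Et3SiOTf, 2,6-lutidine, CH2Cl2, −78 → 0 °C
Reagents that add atoms: triethylsilyl triflate, CC[Si](CC)(CC)OS(=O)(=O)C(F)(F)F
Why: Silyl triflate/lutidine silylation caps even hindered tertiary alcohols without an alkoxide, so retro-aldol and epimerisation at C7 are excluded and the C6 oxygen is masked for the organolithium steps.

Step 4
Reactants: 8 silylated imide
Product: 9 (2S)-5-methyl-2-(2-triethylsilyloxypropan-2-yl)hex-4-en-1-ol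
Conditions: LiBH4, H2O (1.1 equiv), Et2O, 0 °C
Reagents that add atoms: none
Why: Reductive removal of the auxiliary with LiBH4 attacks the exocyclic imide carbonyl, passes quickly through the aldehyde stage so that C7 is not epimerised, spares alkene and silyl ether, and returns the auxiliary.

Step 5
Reactants: 9 primary alcohol
Product: 10 triethyl{[(3R)-3-(iodomethyl)-2,6-dimethylhept-5-en-2-yl]oxy}silane
Conditions: PPh3, imidazole, I2 (premixed), CH2Cl2, 0 °C → rt
Reagents that add atoms: iodine, II
Why: Appel-type iodination (Garegg–Samuelsson conditions) activates the only free hydroxyl and displaces it by SN2 at C8, one carbon away from C7, and premixing the reagents leaves no free iodine to attack the prenyl alkene.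

Step 6
Reactants: 11 1,3-dimethoxybenzene
Product: 12 1,5-dimethoxycyclohexa-1,4-diene
Conditions: Na, NH3(l), t-BuOH, THF, −78 → −33 °C
Reagents that add atoms: none
Why: In the Birch reduction the two donor groups steer protonation to the carbon between them and the one para to it, which gives the unconjugated diene with both oxygens on double bonds, that is ring B with its mirror plane and the future C1 as the methylene between the enol ethers.

Step 7
Reactants: 12 1,5-dimethoxycyclohexa-1,4-diene; 10 iodide
Product: 14 triethyl{[(3S)-3-[(2,6-dimethoxycyclohexa-2,5-dien-1-yl)methyl]-2,6-dimethylhept-5-en-2-yl]oxy}silane, via 6-lithio diene 13 (not isolated)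
Conditions: 12 (1.3 equiv), t-BuLi (1.2 equiv), THF, −78 °C; DMPU, 10, −78 → −10 °C
Reagents that add atoms: none
Why: In this lithiation–alkylation of a Birch diene, t-BuLi deprotonates the methylene flanked by both methoxy-bearing carbons, the cyclohexadienyl lithium alkylates at that central carbon and keeps the 1,4-diene, the slow beta-branched iodide is deliberately paired with the still secondary carbanion, and SN2 at C8 leaves C7 untouched.

Step 8
Reactants: 14 monoalkylated diene; 15 geranyl bromide
Product: 17 1-geranyl-1-[(2S)-5-methyl-2-(2-triethylsilyloxypropan-2-yl)hex-4-enyl]-2,6-dimethoxycyclohexa-2,5-diene, via tertiary lithio diene 16 (not isolated)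
Conditions: s-BuLi, THF, −78 → −40 °C; 15, −78 °C → 0 °C
Reagents that add atoms: none
Why: This second lithiation–alkylation at the same carbon builds the quaternary C1 with the most reactive partner, an allylic bromide that reacts by direct SN2 with the E geometry kept, and the two identical ring arms mean that C1 is not yet a stereocentre.

Step 9
Reactants: 17 silyl ether
Product: 18 (3S)-3-[(1-geranyl-2,6-dimethoxycyclohexa-2,5-dien-1-yl)methyl]-2,6-dimethylhept-5-en-2-ol
Conditions: Bu4NF, THF, rt → 40 °C; chromatography on Et3N-washed silica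
Reagents that add atoms: none
Why: Fluoride desilylation runs under basic conditions, which the acid-labile bis(enol ether), the skipped diene and the trisubstituted alkenes all tolerate.

Step 10
Reactants: 18 tertiary alcohol
Product: 20 (3S)-3-[(1-geranyl-2,6-dimethoxycyclohexa-2,5-dien-1-yl)methyl]-2,6-dimethylhept-5-en-2-yl acetate, via lithium alkoxide 19 (not isolated)
Conditions: n-BuLi (1.05 equiv), THF, −78 °C; Ac2O, −78 → 0 °C
Reagents that add atoms: acetic anhydride, CC(=O)OC(C)=O
Why: O-acylation of a preformed lithium alkoxide esterifies even a hindered tertiary alcohol under strictly basic conditions and gives a storable nucleofuge, which avoids any acidic alcohol-to-chloride exchange in the presence of two enol ethers.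

Step 11
Reactants: 20 tertiary acetate
Product: 22 (1R,5R,7S)-1-geranyl-2-methoxy-6,6-dimethyl-7-prenylbicyclo[3.3.1]non-2-en-9-one, via tertiary chloride 21 (not isolated)
Conditions: TiCl4 (2.2 equiv), 2,6-di-tert-butyl-4-methylpyridine (1 equiv), CH2Cl2, −78 °C; aq NaHCO3 at −78 °C
Reagents that add atoms: none
Why: TiCl4 first swaps the tertiary acetate for chloride and then ionises 21 reversibly to the C6 dimethyl-substituted cation, the enol ether carbon C5 adds to it, and the C9 methoxy-oxocarbenium ion, which cannot shed a proton without making a bridgehead alkene, is demethylated by chloride at its methyl group to give the ketone and chloromethane. The closest known reaction types are the Lewis-acid SN1 alpha-tert-alkylation of enol ethers with tertiary halides or acetates and the epoxide-triggered cationic closures of 1,1-dialkyl-2,6-dimethoxycyclohexa-2,5-dienes to bicyclo[3.3.1]nonanes. Ring A (C1-C8-C7-C6-C5-C9) closes in a 6-(enol-endo)-exo mode, that is 6-endo-trig as seen from the C5=C9 double bond, which ends inside the new ring, and exo as seen from C6, whose leaving group departs outside it. C7 is the only control element: in the chair-like transition state its prenyl group stays equatorial (exo), whereas closure through the other enol ether would push it axial under the diene ring, so the choice of enol ether fixes C1, and C5 follows because the one-carbon bridge can only span the ring cis. The step needs group selectivity between two diastereotopic enol ethers, secured by that chair, and chemoselectivity over the geranyl C2'=C3' alkene (a conceivable six-ring closure) and the prenyl alkene, secured by the far higher nucleophilicity of an alkyl enol ether, while the hindered pyridine mops up stray HCl so that neither enol ethers nor alkenes are protonated. Making the chloride only in the flask avoids preparing, purifying or storing a tertiary chloride beside two enol ethers.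

Step 12
Reactants: 22 bicyclic enol ether
Product: 23 (1R,5S,7S)-1-geranyl-2-methoxy-6,6-dimethyl-7-prenylbicyclo[3.3.1]non-2-ene-4,9-dione
Conditions: PhI(OAc)2, t-BuOOH (decane), K2CO3, EtOAc, −20 °C
Reagents that add atoms: tert-butyl hydroperoxide, CC(C)(C)OO
Why: In this radical allylic oxidation, tert-butylperoxy radicals from the trivalent iodine reagent give an allylic peroxide that collapses in Kornblum–DeLaMare fashion; the C4–H bonds next to the electron-rich C2=C3 enol ether are abstracted ahead of the prenyl and geranyl allylic C–H bonds, as is known for this class of bicyclic enol ethers, and the deactivated vinylogous ester resists further oxidation.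

Step 13
Reactants: 23 vinylogous ester
Product: 25 (1R,5R,7S)-1-geranyl-2-methoxy-6,6-dimethyl-7-prenyl-3-(trimethylsilyl)bicyclo[3.3.1]non-2-ene-4,9-dione, via C3-lithio compound 24 (not isolated)
Conditions: 2,2,6,6-tetramethylpiperidine, n-BuLi, THF, 0 °C; then Me3SiCl and 23, −78 °C (in situ quench)
Reagents that add atoms: chlorotrimethylsilane, C[Si](C)(C)Cl
Why: In this vinylic lithiation with in situ silyl trapping, the sp2 C3–H between the methoxy-bearing C2 and the C4 carbonyl is the kinetically preferred site for the bulky amide, so C3 is blocked before the shielded bridgehead is addressed.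

Step 14
Reactants: 25 C3-silylated vinylogous ester; 26 prenyl bromide
Product: 28 (1R,5R,7S)-1-geranyl-2-methoxy-6,6-dimethyl-5,7-diprenyl-3-(trimethylsilyl)bicyclo[3.3.1]non-2-ene-4,9-dione, via C5 bridgehead lithium compound 27 (not isolated)
Conditions: LiN(i-Pr)2 (excess), THF, −78 °C; 26 (excess), −78 → 0 °C
Reagents that add atoms: none
Why: In this bridgehead lithiation–alkylation, C5–H is the only acidic hydrogen left once C3 is blocked, it is flanked by the C4 and C9 carbonyls, the pyramidal carbanion (no enolate, by Bredt's rule) cannot invert, and so the allylic bromide enters with the configuration set in step 11.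

Step 15
Reactants: 28 C5-prenylated silane
Product: 29 (1R,5S,7S)-1-geranyl-2-methoxy-6,6-dimethyl-5,7-diprenylbicyclo[3.3.1]non-2-ene-4,9-dione
Conditions: Bu4NF, THF, 0 °C
Reagents that add atoms: none
Why: Fluoride protodesilylation of an alpha-silyl enone is fast because the departing vinyl anion is stabilised by the C4 carbonyl, and nothing else in the molecule responds to fluoride.

Step 16
Reactants: 30 3,4-dihydroxybenzoic acid
Product: 31 tert-butyldimethylsilyl 3,4-bis(tert-butyldimethylsilyloxy)benzoate
Conditions: t-BuMe2SiCl (3.5 equiv), imidazole, DMF, rt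
Reagents that add atoms: tert-butyldimethylsilyl chloride, CC(C)(C)[Si](C)(C)Cl
Why: Exhaustive imidazole-promoted silylation masks both phenols and turns the acid into a silyl ester in one operation.

Step 17
Reactants: 31 tris-silyl compound
Product: 32 3,4-bis(tert-butyldimethylsilyloxy)benzoyl chloride
Conditions: (COCl)2, DMF (cat.), CH2Cl2, 0 °C → rt; used crude
Reagents that add atoms: oxalyl chloride, O=C(Cl)C(=O)Cl
Why: Vilsmeier-type activation converts a silyl ester directly into the acid chloride under neutral conditions, so no HCl is released and the aryl silyl ethers stay in place.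

Step 18
Reactants: 29 vinylogous ester; 32 aroyl chloride
Product: 34 (1R,5R,7S)-3-[3,4-bis(tert-butyldimethylsilyloxy)benzoyl]-1-geranyl-2-methoxy-6,6-dimethyl-5,7-diprenylbicyclo[3.3.1]non-2-ene-4,9-dione, via C3-lithio compound 33 (not isolated)
Conditions: 2,2,6,6-tetramethylpiperidine, n-BuLi, THF, 0 °C; 29, −78 °C; 32, −78 °C → −20 °C
Reagents that add atoms: none
Why: In this vinylic lithiation–acylation both bridgeheads are now quaternary, so C3–H is the only site the amide can deprotonate, the vinyllithium is acylated by the acid chloride, and the crowded cross-conjugated ketone formed resists a second addition.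

Step 19
Reactants: 34 O-methyl bis-silyl precursor
Product: 35 (1R,5R,7S)-3-[3,4-bis(tert-butyldimethylsilyloxy)benzoyl]-1-geranyl-2-hydroxy-6,6-dimethyl-5,7-diprenylbicyclo[3.3.1]non-2-ene-4,9-dione
Conditions: LiCl, DMSO, 120 °C, argon; dilute aq HCl (pH 3) on work-up
Reagents that add atoms: none
Why: In this Krapcho-type dealkylation chloride attacks the methyl group by SN2 and expels the strongly stabilised triketone enolate, no stereocentre or alkene is touched, and any partial loss of aryl silyl groups is harmless because the next step removes them.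

Step 20
Reactants: 35 bis-silyl ether
Product: 36 target CNP0160101.4, (1R,5R,7S)-3-(3,4-dihydroxybenzoyl)-1-geranyl-2-hydroxy-6,6-dimethyl-5,7-diprenylbicyclo[3.3.1]non-2-ene-4,9-dione
Conditions: Et3N·3HF, THF, rt, argon
Reagents that add atoms: none
Why: Fluoride cleavage of aryl silyl ethers under mildly acidic buffering frees the catechol without the strong base that would invite air oxidation or retro-Claisen loss of the aroyl group, and without the strong acid that would cyclise the enol onto a prenyl group.

Compound list
1 | 5-methylhex-4-enoic acid | CC(C)=CCCC(=O)O | starting material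
2 | (S)-4-benzyl-1,3-oxazolidin-2-one | O=C1N[C@@H](Cc2ccccc2)CO1 | starting material
3 | 5-methylhex-4-enoic pivalic anhydride | CC(C)=CCCC(=O)OC(=O)C(C)(C)C | intermediate
4 | (S)-4-benzyl-3-(5-methylhex-4-enoyl)-1,3-oxazolidin-2-one | CC(C)=CCCC(=O)N1[C@@H](Cc2ccccc2)COC1=O | intermediate
5 | acetone | CC(C)=O | starting material
6 | lithium (Z)-enolate of 4 | [Li]O/C(=C\CC=C(C)C)N1[C@@H](Cc2ccccc2)COC1=O | intermediate
7 | (S)-4-benzyl-3-[(2R)-2-(2-hydroxypropan-2-yl)-5-methylhex-4-enoyl]-1,3-oxazolidin-2-one | CC(C)=CC[C@H](C(C)(C)O)C(=O)N1[C@@H](Cc2ccccc2)COC1=O | intermediate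
8 | triethylsilyl ether of 7 (2R) | CC(C)=CC[C@H](C(C)(C)O[Si](CC)(CC)CC)C(=O)N1[C@@H](Cc2ccccc2)COC1=O | intermediate
9 | (2S)-5-methyl-2-(2-triethylsilyloxypropan-2-yl)hex-4-en-1-ol | CC(C)=CC[C@@H](CO)C(C)(C)O[Si](CC)(CC)CC | intermediate
10 | triethyl{[(3R)-3-(iodomethyl)-2,6-dimethylhept-5-en-2-yl]oxy}silane | CC(C)=CC[C@@H](CI)C(C)(C)O[Si](CC)(CC)CC | intermediate
11 | 1,3-dimethoxybenzene | COc1cccc(OC)c1 | starting material
12 | 1,5-dimethoxycyclohexa-1,4-diene | COC1=CCC=C(OC)C1 | intermediate
13 | 6-lithio-1,5-dimethoxycyclohexa-1,4-diene | [Li]C1C(OC)=CCC=C1OC | intermediate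
14 | monoalkylated diene, C7 S, C1 still bearing H | COC1=CCC=C(OC)C1C[C@H](CC=C(C)C)C(C)(C)O[Si](CC)(CC)CC | intermediate
15 | geranyl bromide (E) | CC(C)=CCC/C(C)=C/CBr | starting material
16 | C1-lithio derivative of 14 | [Li]C1(C[C@H](CC=C(C)C)C(C)(C)O[Si](CC)(CC)CC)C(OC)=CCC=C1OC | intermediate
17 | 1-geranyl-1-[(2S)-5-methyl-2-(2-triethylsilyloxypropan-2-yl)hex-4-enyl]-2,6-dimethoxycyclohexa-2,5-diene | CC(C)=CCC/C(C)=C/CC1(C[C@H](CC=C(C)C)C(C)(C)O[Si](CC)(CC)CC)C(OC)=CCC=C1OC | intermediate
18 | tertiary alcohol from 17 (C7 S) | CC(C)=CCC/C(C)=C/CC1(C[C@H](CC=C(C)C)C(C)(C)O)C(OC)=CCC=C1OC | intermediate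
19 | lithium alkoxide of 18 | CC(C)=CCC/C(C)=C/CC1(C[C@H](CC=C(C)C)C(C)(C)O[Li])C(OC)=CCC=C1OC | intermediate
20 | tertiary acetate of 18 (C7 S), storable key-step precursor | CC(C)=CCC/C(C)=C/CC1(C[C@H](CC=C(C)C)C(C)(C)OC(C)=O)C(OC)=CCC=C1OC | intermediate
21 | 1-[(2S)-2-(2-chloropropan-2-yl)-5-methylhex-4-enyl]-1-geranyl-2,6-dimethoxycyclohexa-2,5-diene | CC(C)=CCC/C(C)=C/CC1(C[C@H](CC=C(C)C)C(C)(C)Cl)C(OC)=CCC=C1OC | intermediate
22 | (1R,5R,7S)-1-geranyl-2-methoxy-6,6-dimethyl-7-prenylbicyclo[3.3.1]non-2-en-9-one (C5–H, C7 prenyl exo) | CC(C)=CCC/C(C)=C/C[C@@]12C[C@H](CC=C(C)C)C(C)(C)[C@@H](CC=C1OC)C2=O | intermediate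
23 | (1R,5S,7S)-4,9-dione (C4 ketone added to 22) | CC(C)=CCC/C(C)=C/C[C@@]12C[C@H](CC=C(C)C)C(C)(C)[C@@H](C(=O)C=C1OC)C2=O | intermediate
24 | C3-lithio derivative of 23 | CC(C)=CCC/C(C)=C/C[C@@]12C[C@H](CC=C(C)C)C(C)(C)[C@@H](C(=O)C([Li])=C1OC)C2=O | intermediate
25 | (1R,5R,7S)-3-trimethylsilyl derivative of 23 | CC(C)=CCC/C(C)=C/C[C@@]12C[C@H](CC=C(C)C)C(C)(C)[C@@H](C(=O)C([Si](C)(C)C)=C1OC)C2=O | intermediate
26 | prenyl bromide | CC(C)=CCBr | starting material
27 | C5 bridgehead lithium derivative of 25 | CC(C)=CCC/C(C)=C/C[C@@]12C[C@H](CC=C(C)C)C(C)(C)[C@@]([Li])(C(=O)C([Si](C)(C)C)=C1OC)C2=O | intermediate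
28 | (1R,5R,7S)-5-prenyl-3-trimethylsilyl compound | CC(C)=CCC/C(C)=C/C[C@@]12C[C@H](CC=C(C)C)C(C)(C)[C@@](CC=C(C)C)(C(=O)C([Si](C)(C)C)=C1OC)C2=O | intermediate
29 | (1R,5S,7S)-1-geranyl-2-methoxy-6,6-dimethyl-5,7-diprenylbicyclo[3.3.1]non-2-ene-4,9-dione | CC(C)=CCC/C(C)=C/C[C@@]12C[C@H](CC=C(C)C)C(C)(C)[C@@](CC=C(C)C)(C(=O)C=C1OC)C2=O | intermediate
30 | 3,4-dihydroxybenzoic acid | O=C(O)c1ccc(O)c(O)c1 | starting material
31 | tert-butyldimethylsilyl 3,4-bis(tert-butyldimethylsilyloxy)benzoate | CC(C)(C)[Si](C)(C)OC(=O)c1ccc(O[Si](C)(C)C(C)(C)C)c(O[Si](C)(C)C(C)(C)C)c1 | intermediate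
32 | 3,4-bis(tert-butyldimethylsilyloxy)benzoyl chloride | O=C(Cl)c1ccc(O[Si](C)(C)C(C)(C)C)c(O[Si](C)(C)C(C)(C)C)c1 | intermediate
33 | C3-lithio derivative of 29 | CC(C)=CCC/C(C)=C/C[C@@]12C[C@H](CC=C(C)C)C(C)(C)[C@@](CC=C(C)C)(C(=O)C([Li])=C1OC)C2=O | intermediate
34 | (1R,5R,7S)-3-aroyl O-methyl bis-silyl precursor | CC(C)=CCC/C(C)=C/C[C@@]12C[C@H](CC=C(C)C)C(C)(C)[C@@](CC=C(C)C)(C(=O)C(C(=O)c3ccc(O[Si](C)(C)C(C)(C)C)c(O[Si](C)(C)C(C)(C)C)c3)=C1OC)C2=O | intermediate
35 | (1R,5R,7S)-enolised triketone, catechol still bis-silylated | CC(C)=CCC/C(C)=C/C[C@@]12C[C@H](CC=C(C)C)C(C)(C)[C@@](CC=C(C)C)(C(=O)C(C(=O)c3ccc(O[Si](C)(C)C(C)(C)C)c(O[Si](C)(C)C(C)(C)C)c3)=C1O)C2=O | intermediate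
36 | CNP0160101.4, (1R,5R,7S) | CC(C)=CCC/C(C)=C/C[C@@]12C[C@H](CC=C(C)C)C(C)(C)[C@@](CC=C(C)C)(C(=O)C(C(=O)c3ccc(O)c(O)c3)=C1O)C2=O | target

Total step count: 20
Longest linear sequence: 17 steps (1–5, 7–15, 18–20)

Steps most likely to fail

1. Step 11 (key step).
What may go wrong: ring closure may be outrun by proton loss from the C6 cation or by a 1,2-hydride shift from C7. The cation may also be captured by the geranyl C2'=C3' double bond, or the very acid-sensitive bis(enol ether) may degrade under the Lewis acid before ionisation.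
Fallback: raise the oxidation level first, so that the nucleophile becomes acid-stable and the cation can be made with a Brønsted acid. The fallback sets out from alcohol 18. C4H2 lies on the mirror plane, so its oxidation keeps C1 prochiral. Bis-allylic oxidation with (C5H5NH)2Cr2O7 and t-BuOOH on Celite in benzene should give the cross-conjugated 4,4-dialkyl-3,5-dimethoxycyclohexa-2,5-dienone alcohol F1. This doubly vinylogous ester tolerates acid, so the tertiary alcohol can be ionised in HCO2H with LiBr at 0 °C → rt. The same C5–C6 bond forms through the same chair, and bromide takes the methyl group from the oxocarbenium ion. The fallback comes back to the route at 23, and steps 10 to 12 are bypassed.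

2. Step 14.
What may go wrong: deprotonation of the C5–H may be slow or incomplete because the C6 gem-dimethyl group shields it. Capture of the hindered bridgehead carbanion by prenyl bromide may also be sluggish, with proton return or SN2' attack competing.
Fallback: replace the polar C–C bond formation by a radical one. It sets out from 25. The bridgehead lithium compound 27 is trapped with the small electrophile I2 (LiN(i-Pr)2, THF, −78 °C; I2) to give the bridgehead iodide F2. Keck radical allylation (Bu3SnCH2CH=CH2, Et3B, air, benzene, rt) then gives the C5-allyl compound F3, since the bridgehead radical cannot invert. Cross-metathesis with 2-methylbut-2-ene and second-generation Hoveyda–Grubbs catalyst converts the only terminal alkene into the prenyl group, and the route is rejoined at 28.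

3. Step 7.
What may go wrong: SN2 displacement at the beta-branched C8 may be so slow that the thermally fragile cyclohexadienyl lithium decays on warming, by rearomatisation through loss of hydride or methoxide. Elimination or iodine–lithium exchange may compete as well.
Fallback: form the C1–C8 bond on the arene and dearomatise afterwards. It sets out from 11 and 10. Lithiation of 11 between the two methoxy groups (n-BuLi, THF, 0 °C → rt) gives the robust 2-lithio-1,3-dimethoxybenzene F4. This can be heated with iodide 10 (THF–DMPU, up to reflux) to give the 2-alkyl-1,3-dimethoxybenzene F5. Birch reduction (Li, NH3(l), t-BuOH, THF, −78 → −33 °C) spares the isolated trisubstituted alkene and the silyl ether and comes back to the route at 14.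

Further compounds
F1 | step 11 | 4-geranyl-4-[(2S)-2-(2-hydroxypropan-2-yl)-5-methylhex-4-enyl]-3,5-dimethoxycyclohexa-2,5-dien-1-one | CC(C)=CCC/C(C)=C/CC1(C[C@H](CC=C(C)C)C(C)(C)O)C(OC)=CC(=O)C=C1OC
F2 | step 14 | C5-iodo analogue of 25 (iodine in place of the bridgehead hydrogen, C1 and C7 unchanged) | CC(C)=CCC/C(C)=C/C[C@@]12C[C@H](CC=C(C)C)C(C)(C)[C@@](I)(C(=O)C([Si](C)(C)C)=C1OC)C2=O
F3 | step 14 | C5-allyl analogue of 28 (allyl in place of the C5 prenyl) | CC(C)=CCC/C(C)=C/C[C@@]12C[C@H](CC=C(C)C)C(C)(C)[C@@](CC=C)(C(=O)C([Si](C)(C)C)=C1OC)C2=O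
F4 | step 7 | 2-lithio-1,3-dimethoxybenzene | [Li]c1c(OC)cccc1OC
F5 | step 7 | triethyl{[(3S)-3-[(2,6-dimethoxyphenyl)methyl]-2,6-dimethylhept-5-en-2-yl]oxy}silane | COc1cccc(OC)c1C[C@H](CC=C(C)C)C(C)(C)O[Si](CC)(CC)CC
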